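**Plan**
- Retrosynthetic cuts, in order: the C8–CH(iPr) bond (Friedel–Crafts-type Michael addition, last step); the exocyclic C=C of the alkylidene triketone (Knoevenagel); in the triketone ring the C1(=O)–C2(Me) and C3(OMe)–C4(Me)2 bonds together (two-carbon ring expansion); the C2–phenyl bond of the flavanone (conjugate addition to a chromone).
- Enabling feature: in the methoxy-triketone ring the quaternary CMe2 carbon lies between two oxygenated sp2 carbons and C(Me)=C(OMe) is a 1-methoxypropyne unit. The ring is therefore a 2,2-dimethylcyclobutane-1,3-dione (as silyl enol ether) whose strained acyl–CMe2 bond has taken up the alkyne, which fixes the OMe position without any O-methylation.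
- Forward order: four-membered ring by ketene/ynol ether [2+2]; six-membered triketone ring by nickel-catalysed insertion of 1-methoxypropyne (the four-ring and the silyl group are the helpers, both gone at the end of that step); Knoevenagel. Separately: ring A oxygen pattern by C–H borylation, pyranone ring by the enaminone route, phenyl at C2, then union at C8.
- Stereochemistry: C2 (S) from ligand-controlled conjugate addition of phenylboronic acid to the chromone; the benzylic methine (R) from a chiral-phosphoric-acid-controlled addition of C8 to the alkylidene in the last step, its epimer being a separable diastereomer.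

Key step: step 5

Assumption: the (R)-pyridine-oxazoline ligand in step 12 is taken to give (2S); if a first run shows the opposite sense, the enantiomeric ligand is used with nothing else changed. In step 14 the phosphoric acid enantiomer is chosen to deliver (1R), the sense being checked in a first run.

**Step 1**
Reactants: 1 2-chloro-1,1-dimethoxyethane
Product: 3 1-methoxyprop-1-yne, via sodium methoxyacetylide 2 (not isolated)
Conditions: NaNH2 (3 equiv), liquid NH3, −33 °C; then MeI, −40 °C; aqueous work-up, distillation
Reagents that add atoms: iodomethane, CI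
Why: Twofold elimination (loss of methanol, then of HCl) by sodium amide gives the alkoxyacetylide, which is C-methylated by iodomethane in an SN2 reaction, the standard route to 1-alkoxyalk-1-ynes.

**Step 2**
Reactants: 4 isobutyryl chloride; 5 ethoxyacetylene
Product: 7 3-ethoxy-4,4-dimethylcyclobut-2-en-1-one, via dimethylketene 6 (not isolated)
Conditions: Et3N, CH2Cl2, 0 °C to rt, slow addition of 4
Reagents that add atoms: none
Why: Dehydrochlorination gives dimethylketene, whose [2+2] cycloaddition with the ynol ether is regiospecific (nucleophilic alkyne CH carbon to the ketene carbonyl carbon), a known ketene–alkoxyalkyne cyclobutenone synthesis.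

**Step 3**
Reactants: 7 3-ethoxy-4,4-dimethylcyclobut-2-en-1-one
Product: 8 3-hydroxy-4,4-dimethylcyclobut-2-en-1-one
Conditions: 1 M aq. HCl, THF, rt
Reagents that add atoms: water, O
Why: Acid hydrolysis of the vinylogous ester (addition–elimination at C3) gives the strongly acidic enol of 2,2-dimethylcyclobutane-1,3-dione, and dilute acid avoids the base-induced retro-Claisen ring opening.

**Step 4**
Reactants: 8 3-hydroxy-4,4-dimethylcyclobut-2-en-1-one
Product: 9 4,4-dimethyl-3-[(triisopropylsilyl)oxy]cyclobut-2-en-1-one
Conditions: TIPSCl, Et3N, CH2Cl2, 0 °C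
Reagents that add atoms: chlorotriisopropylsilane, CC(C)[Si](Cl)(C(C)C)C(C)C
Why: O-Silylation of the vinylogous acid masks the OH (which would add to the ynol ether and quench zerovalent nickel) as a neutral silyl enol ether, and since the two carbonyl positions of 8 are equivalent only one product can form.

**Step 5**
Reactants: 9 4,4-dimethyl-3-[(triisopropylsilyl)oxy]cyclobut-2-en-1-one; 3 1-methoxyprop-1-yne
Product: 11 5-hydroxy-3-methoxy-2,4,4-trimethylcyclohexa-2,5-dien-1-one, via silyl dienone 10 (not isolated)
Conditions: Ni(cod)2 (10 mol%), PPh3 (20 mol%), toluene, 0 °C to rt, 3 added over 2 h; then 1 M aq. HCl, THF, 0 °C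
Reagents that add atoms: none
Why: Proposed new method: zerovalent nickel should join the C≡C bond of 3 and the ring C=O of 9 by oxidative cyclization, the nucleophilic methyl-bearing alkyne carbon bonding to the acyl carbon C1 and nickel to the methoxy-bearing carbon, after which β-carbon elimination moves the quaternary C4 from C1 to nickel with release of the four-ring strain and C(sp2)–C(sp3) reductive elimination joins C(OMe) to CMe2 (direct insertion of nickel into the acyl–CMe2 bond followed by alkyne insertion would lead to the same nickelacycle). The closest known reaction types are the nickel-catalysed alkyne insertion into cyclobutenones that ends in phenols and the nickel-catalysed [4+2] ring expansion of cyclobutanones with alkynes, whereas a 4,4-disubstituted 3-silyloxycyclobutenone with an ynol ether, where the product cannot aromatise, has not been shown. The six-membered ring closes as a formal [4+2] two-carbon ring expansion, the four ring carbons of 9 plus the two alkyne carbons, and its last bond forms by reductive elimination from a seven-membered nickelacycle. No stereocentre is formed. The step needs cleavage of C1–C4 and not of C1–C2, secured because C4 is the only sp3 carbon on the carbonyl and the C2=C3 enol ether bond is strong, and it needs the alkyne orientation methyl-carbon to acyl, secured by the polarisation of the ynol ether. It also needs the thermal vinylketene route (which would place the alkyne between C1 and C2 and give the isomeric methyl ether) to stay closed, secured by working at or below room temperature, while the quaternary C4 keeps the dienone from tautomerising to a phenol and the silyl enol ether is hydrolysed in the acidic work-up.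

**Step 6**
Reactants: 11 5-hydroxy-3-methoxy-2,4,4-trimethylcyclohexa-2,5-dien-1-one; 12 isobutyraldehyde
Product: 14 5-methoxy-4,6,6-trimethyl-2-(2-methylpropylidene)cyclohex-4-ene-1,3-dione (mixture of alkene geometries), via Mannich base 13 (not isolated)
Conditions: piperidine (1.1 equiv), CH2Cl2, 0 °C to rt; then 1 M aq. HCl, 0 °C
Reagents that add atoms: none
Why: A Mannich reaction at C6, the only nucleophilic CH of the enolate, followed by acid-induced loss of piperidine amounts to a Knoevenagel condensation of the kind used for isobutylidene β-triketones, and the enolate form protects the methyl enol ether from amine exchange.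

**Step 7**
Reactants: 15 1,3-dimethoxy-2-methylbenzene
Product: 17 3,5-dimethoxy-4-methylphenol, via arylboronate 16 (not isolated)
Conditions: B2pin2, [Ir(OMe)(cod)]2 (1.5 mol%), 4,4'-di-tert-butyl-2,2'-bipyridine (3 mol%), THF, 80 °C; then 30% aq. H2O2, NaOH, 0 °C
Reagents that add atoms: hydrogen peroxide, OO
Why: Iridium-catalysed C–H borylation is sterically controlled and should go to C5, the only ring CH without an ortho substituent, and oxidation of the C–B bond gives the phenol whose oxygen becomes O1 of the flavanone, para to the C-methyl group.

**Step 8**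
Reactants: 17 3,5-dimethoxy-4-methylphenol
Product: 18 1-(6-hydroxy-2,4-dimethoxy-3-methylphenyl)ethan-1-one
Conditions: Ac2O, BF3·OEt2 (2 equiv), 0 to 50 °C; then H2O/MeOH, 50 °C
Reagents that add atoms: acetic anhydride, CC(=O)OC(C)=O
Why: Friedel–Crafts acylation (by way of O-acetylation and Fries shift to the BF2 chelate) can only take place ortho to the free OH because the para position carries the methyl group, which places the acetyl group next to the one free phenol oxygen.

**Step 9**
Reactants: 18 1-(6-hydroxy-2,4-dimethoxy-3-methylphenyl)ethan-1-one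
Product: 20 5,7-dimethoxy-6-methyl-4H-chromen-4-one, via enaminone 19 (not isolated)
Conditions: Me2NCH(OMe)2, toluene, 100 °C; then conc. HCl, CH2Cl2, rt
Reagents that add atoms: N,N-dimethylformamide dimethyl acetal, COC(OC)N(C)C
Why: Condensation of the methyl ketone with the amide acetal gives the enaminone, and acid-induced conjugate addition of the only free ortho OH with loss of dimethylamine closes the pyranone ring (enaminone route to chromones), so the C-methyl group ends at C6 without ambiguity.

**Step 10**
Reactants: 20 5,7-dimethoxy-6-methyl-4H-chromen-4-one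
Product: 21 5,7-dihydroxy-6-methyl-4H-chromen-4-one
Conditions: BBr3 (5 equiv), CH2Cl2, −78 °C to rt; then H2O
Reagents that add atoms: none
Why: Lewis-acid ether cleavage by BBr3 removes both O-methyl groups at the robust, achiral chromone stage, where no stereocentre can be lost.

**Step 11**
Reactants: 21 5,7-dihydroxy-6-methyl-4H-chromen-4-one
Product: 22 5,7-bis(benzyloxy)-6-methyl-4H-chromen-4-one
Conditions: BnBr, K2CO3, DMF, 70 °C
Reagents that add atoms: benzyl bromide, BrCc1ccccc1
Why: Williamson O-benzylation masks both phenols (a free 5-OH next to the 4-C=O would chelate palladium in the next step) with groups that can later be removed under neutral conditions.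

**Step 12**
Reactants: 22 5,7-bis(benzyloxy)-6-methyl-4H-chromen-4-one; 23 phenylboronic acid
Product: 24 (2S)-5,7-bis(benzyloxy)-6-methyl-2-phenyl-2,3-dihydro-4H-chromen-4-one
Conditions: Pd(OCOCF3)2 (5 mol%), (R)-4-tert-butyl-2-(pyridin-2-yl)-4,5-dihydrooxazole (6 mol%), NH4PF6 (30 mol%), H2O (5 equiv), ClCH2CH2Cl, 60 °C
Reagents that add atoms: none
Why: In this ligand-controlled conjugate addition of an arylboronic acid to a chromone (Hayashi–Miyaura-type 1,4-addition with a divalent palladium pyridine-oxazoline catalyst), aryl transfer to one face of C2 should fix the (2S) centre and protonation of the palladium enolate gives the flavanone.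

**Step 13**
Reactants: 24 (2S)-5,7-bis(benzyloxy)-6-methyl-2-phenyl-2,3-dihydro-4H-chromen-4-one
Product: 25 (2S)-5,7-dihydroxy-6-methyl-2-phenyl-2,3-dihydro-4H-chromen-4-one
Conditions: H2 (1 atm), Pd/C (10 wt%), EtOAc/MeOH, rt
Reagents that add atoms: none
Why: Hydrogenolysis of the two benzyl ethers over palladium on carbon is neutral, so the 5- and 7-OH groups are freed without enolisation or ring opening and C2 keeps its configuration.

**Step 14**
Reactants: 25 (2S)-5,7-dihydroxy-6-methyl-2-phenyl-2,3-dihydro-4H-chromen-4-one; 14 5-methoxy-4,6,6-trimethyl-2-(2-methylpropylidene)cyclohex-4-ene-1,3-dione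
Product: 26 (2S)-5,7-dihydroxy-8-[(1R)-1-(2-hydroxy-4-methoxy-3,3,5-trimethyl-6-oxocyclohexa-1,4-dien-1-yl)-2-methylpropyl]-6-methyl-2-phenyl-2,3-dihydro-4H-chromen-4-one
Conditions: the appropriate enantiomer of 3,3'-bis(2,4,6-triisopropylphenyl)-1,1'-binaphthyl-2,2'-diyl hydrogen phosphate (10 mol%), 4 Å molecular sieves, CH2Cl2/EtOAc 9:1, −20 °C to rt; chromatography
Reagents that add atoms: none
Why: In this chiral-phosphoric-acid-catalysed Friedel–Crafts-type Michael addition the acid should bind the alkylidene dione carbonyl through P–OH and the 7-OH through P=O, so that C8, the only free carbon of ring A, adds to one face of the exocyclic CH and sets the (R) methine under catalyst control while C2 is untouched under base-free conditions; the (S) epimer is a diastereomer and is removed by chromatography.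

**Compound list**
1 | 2-chloro-1,1-dimethoxyethane | COC(CCl)OC | starting material
2 | sodium methoxyacetylide | [Na+].[C-]#COC | intermediate (not isolated)
3 | 1-methoxyprop-1-yne | CC#COC | intermediate
4 | isobutyryl chloride | CC(C)C(Cl)=O | starting material
5 | ethoxyacetylene | CCOC#C | starting material
6 | dimethylketene | CC(C)=C=O | intermediate (not isolated)
7 | 3-ethoxy-4,4-dimethylcyclobut-2-en-1-one | CCOC1=CC(=O)C1(C)C | intermediate
8 | 3-hydroxy-4,4-dimethylcyclobut-2-en-1-one | OC1=CC(=O)C1(C)C | intermediate
9 | 4,4-dimethyl-3-[(triisopropylsilyl)oxy]cyclobut-2-en-1-one | CC(C)[Si](OC1=CC(=O)C1(C)C)(C(C)C)C(C)C | intermediate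
10 | 3-methoxy-2,4,4-trimethyl-5-[(triisopropylsilyl)oxy]cyclohexa-2,5-dien-1-one | COC1=C(C)C(=O)C=C(O[Si](C(C)C)(C(C)C)C(C)C)C1(C)C | intermediate (not isolated)
11 | 5-hydroxy-3-methoxy-2,4,4-trimethylcyclohexa-2,5-dien-1-one | COC1=C(C)C(=O)C=C(O)C1(C)C | intermediate
12 | isobutyraldehyde | CC(C)C=O | starting material
13 | 5-hydroxy-3-methoxy-2,4,4-trimethyl-6-[2-methyl-1-(piperidin-1-yl)propyl]cyclohexa-2,5-dien-1-one (racemic Mannich base) | COC1=C(C)C(=O)C(C(N2CCCCC2)C(C)C)=C(O)C1(C)C | intermediate (not isolated)
14 | 5-methoxy-4,6,6-trimethyl-2-(2-methylpropylidene)cyclohex-4-ene-1,3-dione (mixture of alkene geometries) | COC1=C(C)C(=O)C(=CC(C)C)C(=O)C1(C)C | intermediate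
15 | 1,3-dimethoxy-2-methylbenzene | COc1cccc(OC)c1C | starting material
16 | 2-(3,5-dimethoxy-4-methylphenyl)-4,4,5,5-tetramethyl-1,3,2-dioxaborolane | COc1cc(B2OC(C)(C)C(C)(C)O2)cc(OC)c1C | intermediate (not isolated)
17 | 3,5-dimethoxy-4-methylphenol | COc1cc(O)cc(OC)c1C | intermediate
18 | 1-(6-hydroxy-2,4-dimethoxy-3-methylphenyl)ethan-1-one | CC(=O)c1c(O)cc(OC)c(C)c1OC | intermediate
19 | (E)-3-(dimethylamino)-1-(6-hydroxy-2,4-dimethoxy-3-methylphenyl)prop-2-en-1-one | CN(C)/C=C/C(=O)c1c(O)cc(OC)c(C)c1OC | intermediate (not isolated)
20 | 5,7-dimethoxy-6-methyl-4H-chromen-4-one | COc1cc2occc(=O)c2c(OC)c1C | intermediate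
21 | 5,7-dihydroxy-6-methyl-4H-chromen-4-one | Cc1c(O)cc2occc(=O)c2c1O | intermediate
22 | 5,7-bis(benzyloxy)-6-methyl-4H-chromen-4-one | Cc1c(OCc2ccccc2)cc2occc(=O)c2c1OCc1ccccc1 | intermediate
23 | phenylboronic acid | OB(O)c1ccccc1 | starting material
24 | (2S)-5,7-bis(benzyloxy)-6-methyl-2-phenyl-2,3-dihydro-4H-chromen-4-one | O=C1C[C@@H](c2ccccc2)Oc2cc(OCc3ccccc3)c(C)c(OCc3ccccc3)c12 | intermediate
25 | (2S)-5,7-dihydroxy-6-methyl-2-phenyl-2,3-dihydro-4H-chromen-4-one | O=C1C[C@@H](c2ccccc2)Oc2cc(O)c(C)c(O)c12 | intermediate
26 | (2S)-5,7-dihydroxy-8-[(1R)-1-(2-hydroxy-4-methoxy-3,3,5-trimethyl-6-oxocyclohexa-1,4-dien-1-yl)-2-methylpropyl]-6-methyl-2-phenyl-2,3-dihydro-4H-chromen-4-one | COC1=C(C)C(=O)C([C@@H](c2c(O)c(C)c(O)c3c2O[C@H](c2ccccc2)CC3=O)C(C)C)=C(O)C1(C)C | target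

**Step count**
Total: 14 steps. Longest linear sequence: 8 steps (7 to 13, then 14); the triketone branch (2 to 6, then 14) is 6 steps, with step 1 feeding step 5.

**Steps most likely to fail**

1. Step 5. The nickel may fail to open the hindered acyl–CMe2 bond of the electron-rich enone, the ynol ether may be consumed by nickel-mediated oligomerisation, or the alkyne may insert with mixed orientation. The fallback is a thermal annulation with the roles of the partners exchanged and sets out from 3, 4 and 5. Dimethylketene 6, made from 4 and Et3N, is trapped by 3 in a [2+2] cycloaddition to give 3-methoxy-2,4,4-trimethylcyclobut-2-en-1-one F1. Heating F1 with ethoxyacetylene 5 in toluene at 80–90 °C in a sealed tube should give 3-ethoxy-5-methoxy-4,6,6-trimethylcyclohexa-2,4-dien-1-one F2 by a Danheiser-type annulation (electrocyclic opening to the vinylketene, [2+2] with the ynol ether, a second opening, six-electron closure onto CMe2). In F2 the methoxy group already sits between C(Me) and CMe2. Dilute aqueous HCl in THF should hydrolyse the less hindered ethyl enol ether (β to the carbonyl, next to a CH) and give the enol, a tautomer of 11, where the fallback comes back to the route.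

2. Step 14. Facial selectivity at the prochiral alkylidene carbon may be poor, because 14 is a mixture of alkene geometries and the stereocentre of 25 is remote, and the ratio may erode by retro-Michael re-addition. The fallback reverses the polarity and sets out from 25, 12 and 11. Condensation of 25 with isobutyraldehyde 12 and 4-methylbenzenesulfinic acid in aqueous formic acid should give, at C8, the sulfone (2S)-5,7-dihydroxy-6-methyl-8-[2-methyl-1-(4-methylbenzenesulfonyl)propyl]-2-phenyl-2,3-dihydro-4H-chromen-4-one F3 as a mixture of epimers. In a two-phase system (aqueous Na2CO3/CH2Cl2) F3 should lose sulfinate to give the ortho-quinone methide (2S)-5-hydroxy-6-methyl-8-(2-methylpropylidene)-2-phenyl-2,3-dihydro-4H-chromene-4,7(8H)-dione F4. The enol 11 then adds to F4 under a quinine- or quinidine-derived bifunctional squaramide catalyst (the one found in a two-run screen to give 26), both epimers of F3 converging on the same planar intermediate. The fallback comes back to the route at 26.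

3. Step 12. Carbopalladation of the electron-rich chromone with its peri benzyloxy group may be slow, the boronic acid may be lost by protodeboronation and homocoupling, and facial control may be incomplete. The fallback is a kinetic resolution and sets out from 22 and 23. Conjugate addition with Pd(OCOCF3)2 and achiral 2,2'-bipyridine should give racemic 5,7-bis(benzyloxy)-6-methyl-2-phenyl-2,3-dihydro-4H-chromen-4-one F5. Noyori-type asymmetric transfer hydrogenation (RuCl(p-cymene)[(R,R)-TsDPEN] or its enantiomer, whichever reduces the (2R) ketone faster, HCO2H/Et3N), stopped near half conversion, should turn the (2R) enantiomer into the cis alcohol (2R,4R)-5,7-bis(benzyloxy)-6-methyl-2-phenylchroman-4-ol F6. The unreacted (2S) ketone is separated by chromatography, and the fallback comes back to the route at 24.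

**Further compounds**
F1 | step 5 | 3-methoxy-2,4,4-trimethylcyclobut-2-en-1-one | COC1=C(C)C(=O)C1(C)C
F2 | step 5 | 3-ethoxy-5-methoxy-4,6,6-trimethylcyclohexa-2,4-dien-1-one | CCOC1=CC(=O)C(C)(C)C(OC)=C1C
F3 | step 14 | (2S)-5,7-dihydroxy-6-methyl-8-[2-methyl-1-(4-methylbenzenesulfonyl)propyl]-2-phenyl-2,3-dihydro-4H-chromen-4-one (both epimers at the sulfonyl carbon) | Cc1ccc(cc1)S(=O)(=O)C(C(C)C)c1c(O)c(C)c(O)c2c1O[C@H](c1ccccc1)CC2=O
F4 | step 14 | (2S)-5-hydroxy-6-methyl-8-(2-methylpropylidene)-2-phenyl-2,3-dihydro-4H-chromene-4,7(8H)-dione | O=C1C[C@@H](c2ccccc2)OC2=C1C(O)=C(C)C(=O)C2=CC(C)C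
F5 | step 12 | racemic 5,7-bis(benzyloxy)-6-methyl-2-phenyl-2,3-dihydro-4H-chromen-4-one | O=C1CC(c2ccccc2)Oc2cc(OCc3ccccc3)c(C)c(OCc3ccccc3)c12
F6 | step 12 | (2R,4R)-5,7-bis(benzyloxy)-6-methyl-2-phenylchroman-4-ol | O[C@@H]1C[C@H](c2ccccc2)Oc2cc(OCc3ccccc3)c(C)c(OCc3ccccc3)c12
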